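**Retrosynthetic overview**
1. Numbering: C1–O-angelate, C2–O-isovalerate, C3–OH, C4 = CMe2, C5–H, C6–H, C7 = O, C8=C9–Me, C10–H, C11–Me; rings: cycloheptane C1–C5/C6/C11, cyclohexenone C6–C11, cyclobutane C5–C6–C11–C10.
2. The strategy rests on the C5–C10 bond, the bond that closes cyclobutane C5–C6–C11–C10 of the bicyclo[3.1.1]heptenone. It is traced back to a C5–NH–C10 pyrrolidine (a 6-azabicyclo[3.2.1]octenone), from which nitrogen is excised as N2.
3. Pyrrolidine: C10–N by intramolecular displacement of an α′-bromide on the C9 enone; C5–N from the C5 ketone through its oxime.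
4. Cyclohexene ring: Diels–Alder of a 2-silyloxybutadiene across C6=C11 of an (R)-4-PMBO-cycloheptadienone; that dienone by ring-closing metathesis (C6=C11) after asymmetric alkynylation of methacrolein (C1) and semihydrogenation (C2=C3).
5. Ring order: cycloheptadienone, cyclohexene, pyrrolidine, cyclobutane; then methyl addition at C9 with oxidative 1,3-transposition to the C7 enone, C1 angelate, dihydroxylation of C2=C3 anti to C1–O, C2 isovalerate.

Key step: step 14

Remark: intermediates are described with the core numbering above; in step 2 the ProPhenol antipode is the one that gives the (S)-carbinol; 2,2-dimethylbut-3-ynoic acid is taken as a catalogue compound.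

**Route**

Step 1
Reactants: 1 2,2-dimethylbut-3-ynoic acid
Product: 3 N-methoxy-N,2,2-trimethylbut-3-ynamide, via acyl imidazole 2 (not isolated)
Conditions: 1,1'-carbonyldiimidazole, CH2Cl2, rt; then MeNHOMe·HCl, rt
Reagents that add atoms: N,O-dimethylhydroxylamine hydrochloride, CNOC.Cl
Why: Weinreb amide formation through the acyl imidazole works on α-quaternary acids because the small imidazolide is readily aminolysed, and no stereocentre is involved.

Step 2
Reactants: 3 N-methoxy-N,2,2-trimethylbut-3-ynamide; 4 methacrolein
Product: 5 (S)-5-hydroxy-N-methoxy-N,2,2,6-tetramethylhept-6-en-3-ynamide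
Conditions: ProPhenol ligand (20 mol %), Me2Zn (3 equiv), Ph3PO (40 mol %), toluene, 0 °C; aq. NH4Cl
Reagents that add atoms: none
Why: Zinc–ProPhenol catalysed asymmetric alkynylation of an enal, a known reaction of terminal alkynes with α-substituted acroleins, should add the alkynylzinc of 3 to one enantioface of methacrolein and set C1 as the (S)-carbinol under catalyst control, the Weinreb amide being inert to Me2Zn.

Step 3
Reactants: 5 (S)-5-hydroxy-N-methoxy-N,2,2,6-tetramethylhept-6-en-3-ynamide
Product: 6 (S)-N-methoxy-5-[(4-methoxybenzyl)oxy]-N,2,2,6-tetramethylhept-6-en-3-ynamide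
Conditions: NaH, 4-methoxybenzyl chloride, Bu4NI (cat.), THF/DMF, 0 °C to rt
Reagents that add atoms: 4-methoxybenzyl chloride, COc1ccc(CCl)cc1
Why: Williamson etherification of the alkoxide, which cannot reach the amide across the linear alkyne, installs the PMB group without touching the stereocentre.

Step 4
Reactants: 6 (S)-N-methoxy-5-[(4-methoxybenzyl)oxy]-N,2,2,6-tetramethylhept-6-en-3-ynamide
Product: 7 (R,Z)-N-methoxy-5-[(4-methoxybenzyl)oxy]-N,2,2,6-tetramethylhepta-3,6-dienamide
Conditions: H2 (1 atm), Pd on CaCO3 poisoned with Pb(OAc)2, quinoline, EtOAc, rt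
Reagents that add atoms: none
Why: Lindlar semihydrogenation delivers H2 syn to the alkyne and stops at the cis C2=C3 alkene that the ring needs, the 1,1-disubstituted alkene and the benzyl ether being much slower to reduce.

Step 5
Reactants: 7 (R,Z)-N-methoxy-5-[(4-methoxybenzyl)oxy]-N,2,2,6-tetramethylhepta-3,6-dienamide
Product: 8 (R,Z)-7-[(4-methoxybenzyl)oxy]-4,4,8-trimethylnona-1,5,8-trien-3-one
Conditions: CH2=CHMgBr (3 equiv), THF, 0 °C; inverse quench into cold 1 M HCl
Reagents that add atoms: vinylmagnesium bromide, C=C[Mg]Br
Why: The Weinreb ketone synthesis stops at the chelated tetrahedral adduct so that a single vinyl group is delivered, and the inverse acidic quench keeps the liberated amine from adding to the vinyl ketone.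

Step 6
Reactants: 8 (R,Z)-7-[(4-methoxybenzyl)oxy]-4,4,8-trimethylnona-1,5,8-trien-3-one
Product: 9 (R)-4-[(4-methoxybenzyl)oxy]-3,7,7-trimethylcyclohepta-2,5-dien-1-one
Conditions: second-generation Grubbs catalyst RuCl2(=CHPh)(PCy3)(H2IMes) (5 mol %), toluene (2 mM), 80 °C
Reagents that add atoms: none
Why: Ring-closing metathesis between the vinyl ketone and the isopropenyl group closes the seven-membered ring as the trisubstituted C6=C11 enone, helped by the cis C2=C3 alkene and the gem-dimethyl group that hold the chain ends together, and C1 is untouched.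

Step 7
Reactants: 10 methyl vinyl ketone
Product: 11 2-(tert-butyldimethylsilyloxy)buta-1,3-diene
Conditions: t-BuMe2SiOTf, Et3N, Et2O, 0 °C
Reagents that add atoms: tert-butyldimethylsilyl trifluoromethanesulfonate, CC(C)(C)[Si](C)(C)OS(=O)(=O)C(F)(F)F
Why: Soft enolisation with O-silylation of the methyl ketone gives the cross-conjugated 2-silyloxy diene, a standard preparation.

Step 8
Reactants: 9 (R)-4-[(4-methoxybenzyl)oxy]-3,7,7-trimethylcyclohepta-2,5-dien-1-one; 11 2-(tert-butyldimethylsilyloxy)buta-1,3-diene
Product: 12 cis-fused bicyclic ketone (C5 ketone; C8=C9 silyl enol ether; C1 OPMB; C2=C3; H-6 and C11-methyl cis to the C1 oxygen)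
Conditions: Tf2NH (10 mol %), 11 (2.5 equiv), CH2Cl2, −78 to −40 °C; Et3N quench
Reagents that add atoms: none
Why: The triflimide-catalysed Diels–Alder reaction of 2-silyloxy dienes is the established way to engage β,β-disubstituted cycloalkenones and form a quaternary ring-fusion carbon; the nucleophilic CH2 terminus next to the silyloxy carbon bonds to the β-carbon C11 (para orientation, giving the C8=C9 enol ether), suprafacial addition gives the cis ring fusion, and the diene approaches anti to the C1 PMB ether, which allylic 1,2-strain with the C11 methyl holds pseudo-axial, so that C11-Me and H-6 end cis to the C1 oxygen.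

Step 9
Reactants: 12 cis-fused bicyclic ketone
Product: 13 C5 oxime of 12
Conditions: NH2OH (50 % in H2O, 10 equiv), EtOH, 70 °C
Reagents that add atoms: hydroxylamine, NO
Why: Oxime formation with excess free hydroxylamine is effective even for α-quaternary ketones and, being non-acidic, spares the silyl enol ether that masks the C9 carbonyl, and no new stereocentre is formed.

Step 10
Reactants: 13 C5 oxime
Product: 15 C5 trifluoroacetamide (N cis to C7), via C5 primary amine 14 (not isolated)
Conditions: LiAlH4, THF, 65 °C; aq. NaOH work-up; then (CF3CO)2O, Et3N, CH2Cl2, 0 °C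
Reagents that add atoms: trifluoroacetic anhydride, O=C(OC(=O)C(F)(F)F)C(F)(F)F
Why: LiAlH4 reduction of the ketoxime gives the primary amine with hydride expected on the convex face of C5 (the face of H-6 and the angular methyl, away from the cyclohexene ring), which puts nitrogen cis to C7 on the concave face where it can later reach C10, and trifluoroacetylation of the crude amine protects it.

Step 11
Reactants: 15 C5 trifluoroacetamide
Product: 16 trifluoroacetamido enone (C9 ketone; C7=C8)
Conditions: Pd(OAc)2 (1.2 equiv), MeCN, 40 °C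
Reagents that add atoms: none
Why: Saegusa–Ito oxidation of the regiodefined C8=C9 silyl enol ether palladates C8 and eliminates a C7 hydrogen, giving the C7=C8 enone with the C9 carbonyl without affecting any stereocentre.

Step 12
Reactants: 16 trifluoroacetamido enone
Product: 18 α′-bromo enone (Br at C10 cis to the C11 methyl), via bis-silyl dienol ether 17 (not isolated)
Conditions: LiN(SiMe3)2 (2.3 equiv), Me3SiCl (2.5 equiv), THF, −78 °C; then NBS, −78 to −20 °C; aq. NaHCO3
Reagents that add atoms: N-bromosuccinimide, O=C1CCC(=O)N1Br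
Why: Kinetic α′-enolisation of the enone at C10 (C8 is vinylic and low temperature avoids γ-deprotonation at C6) followed by bromination of the cross-conjugated silyl dienol ether at its terminal carbon is standard α′-halogenation, and NBS should attack C10 anti to the seven-membered ring so that bromine is cis to the C11 methyl and anti to the nitrogen on C5.

Step 13
Reactants: 18 α′-bromo enone
Product: 20 azatricyclic enone (NH bridging C5 and C10; C9 ketone; C7=C8), via N-trifluoroacetyl azatricycle 19 (not isolated)
Conditions: Cs2CO3, MeCN, 40 °C; then K2CO3, MeOH/H2O, 50 °C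
Reagents that add atoms: none
Why: Intramolecular SN2 N-alkylation (5-exo-tet) of the trifluoroacetamidate at the α-keto carbon closes the pyrrolidine with inversion at C10, the tether allowing bonding only on the face of C5 and elimination being impossible at quaternary C11, after which basic solvolysis removes the trifluoroacetyl group from the now non-enolisable bridged ketone.

Step 14
Reactants: 20 azatricyclic enone
Product: 23 tricyclic cyclobutane enone (C9 ketone; C7=C8; C5–C10 bond formed), via N-benzyloxy hydrazide 21 (not isolated), via isodiazene 22 (not isolated)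
Conditions: N-(benzyloxy)-N-(pivaloyloxy)-4-(trifluoromethyl)benzamide (1.5 equiv), THF, 45 °C
Reagents that add atoms: none
Why: The bridging amine attacks the electrophilic nitrogen of the anomeric amide and displaces pivalate to give hydrazide 21, whose benzyloxy group migrates to the acyl carbon with release of benzyl 4-(trifluoromethyl)benzoate, leaving isodiazene 22; loss of N2 from 22 gives a singlet C5/C10 1,4-biradical that collapses to the C5–C10 bond. The closest known reaction type is the isodiazene-mediated nitrogen deletion of secondary amines, which contracts pyrrolidines to cyclobutanes and bridged azabicycles to the next smaller carbobicycle. Cyclobutane C5–C6–C11–C10 closes by radical–radical recombination between two carbons that are already tied together through C6 and C11, turning the strain-free 6-azabicyclo[3.2.1]octenone into the bicyclo[3.1.1]heptenone, the strain being paid for by N2. C5 and C10 are not newly created but must be retained: each radical centre stays locked in its ring (C5 in the cycloheptene, C10 in the cyclohexenone), so the new bond can only form on the face that nitrogen occupied. The step needs recombination to outrun scission of the C6–C11 bond (which would give an eleven-membered tetraene) and hydrogen-atom transfer; the α-keto stabilisation of the C10 radical eases N2 loss, while the short C5···C10 distance fixed by the cage and the poor alignment of the C6–C11 bond with the enone-delocalised C10 orbital favour closure. The enone, the PMB ether and the C2=C3 alkene are inert to the anomeric amide at 45 °C.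

Step 15
Reactants: 23 tricyclic cyclobutane enone
Product: 24 C9 tertiary allylic alcohol (C9 methyl carbinol; C7=C8)
Conditions: MeLi, CeCl3, THF, −78 °C; aq. NH4Cl
Reagents that add atoms: methyllithium, [Li]C
Why: Organocerium-mediated 1,2-addition of methyl to the non-enolisable enone carbonyl (C10 and C6 are bridgeheads) should proceed from the face of the C5 bridge, opposite the C11 methyl that overhangs the three-carbon bridge, although the configuration of the new carbinol is erased in the next step.

Step 16
Reactants: 24 C9 tertiary allylic alcohol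
Product: 25 transposed enone (C7 ketone; C8=C9 bearing the C9 methyl)
Conditions: pyridinium chlorochromate (C5H5NH)[CrO3Cl] (3 equiv), 4 Å molecular sieves, CH2Cl2, rt
Reagents that add atoms: pyridinium chlorochromate, [O-][Cr](=O)(=O)Cl.c1cc[nH+]cc1
Why: Dauben–Babler oxidative 1,3-transposition, in which the tertiary allylic chromate ester rearranges suprafacially to the C7 chromate and is oxidised, gives the β-methyl enone and has a direct counterpart in the conversion of tertiary allylic alcohols of the pinene series into verbenone-type enones.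

Step 17
Reactants: 25 transposed enone
Product: 26 C1 alcohol
Conditions: DDQ (1.3 equiv), CH2Cl2/pH 7 buffer, 0 °C
Reagents that add atoms: none
Why: Oxidative PMB cleavage by DDQ proceeds by hydride abstraction from the electron-rich benzylic position and hydrolysis of the oxocarbenium ion, leaving the enone and the hindered allylic alcohol intact at 0 °C.

Step 18
Reactants: 26 C1 alcohol
Product: 27 C1 angelate
Conditions: angelic acid, 2,4,6-trichlorobenzoyl chloride, Et3N, toluene, rt; then 26, 75 °C
Reagents that add atoms: angelic acid, C/C=C(/C)C(=O)O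
Why: Yamaguchi-type esterification through the preformed angelic 2,4,6-trichlorobenzoic anhydride in warm toluene acylates hindered secondary alcohols while keeping the Z geometry of the angelate, since no nucleophilic amine is present to isomerise it to the tiglate, and C1 reacts with retention.

Step 19
Reactants: 27 C1 angelate
Product: 28 C1 angelate C2,C3-diol
Conditions: OsO4 (5 mol %), N-methylmorpholine N-oxide, acetone/H2O, rt
Reagents that add atoms: osmium tetroxide, O=[Os](=O)(=O)=O; N-methylmorpholine N-oxide, C[N+]1([O-])CCOCC1; water, O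
Why: Upjohn dihydroxylation adds both oxygens syn to the only electron-rich alkene (the enone and angelate double bonds are deactivated) from the face opposite the allylic C1 acyloxy group, the usual sense for osmylation of allylic esters, giving the C2 and C3 hydroxyls cis to each other and trans to the C1 ester.

Step 20
Reactants: 28 C1 angelate C2,C3-diol
Product: 29 CNP0251293.1 (target)
Conditions: isovaleryl chloride (1.2 equiv), pyridine, CH2Cl2, −20 to 0 °C
Reagents that add atoms: isovaleryl chloride, CC(C)CC(=O)Cl
Why: Selective acylation of the less hindered C2 hydroxyl, the C3 hydroxyl being neopentylic next to the C4 quaternary carbon, completes the target at low temperature where acyl migration is slow.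

**Compound list**
1 | 2,2-dimethylbut-3-ynoic acid | C#CC(C)(C)C(=O)O | starting material
2 | 1-(2,2-dimethylbut-3-ynoyl)imidazole | C#CC(C)(C)C(=O)n1ccnc1 | intermediate
3 | N-methoxy-N,2,2-trimethylbut-3-ynamide | C#CC(C)(C)C(=O)N(C)OC | intermediate
4 | methacrolein | CC(=C)C=O | starting material
5 | (S)-5-hydroxy-N-methoxy-N,2,2,6-tetramethylhept-6-en-3-ynamide | CON(C)C(=O)C(C)(C)C#C[C@@H](O)C(C)=C | intermediate
6 | (S)-N-methoxy-5-[(4-methoxybenzyl)oxy]-N,2,2,6-tetramethylhept-6-en-3-ynamide | CON(C)C(=O)C(C)(C)C#C[C@@H](OCc1ccc(OC)cc1)C(C)=C | intermediate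
7 | (R,Z)-N-methoxy-5-[(4-methoxybenzyl)oxy]-N,2,2,6-tetramethylhepta-3,6-dienamide | CON(C)C(=O)C(C)(C)/C=C\[C@@H](OCc1ccc(OC)cc1)C(C)=C | intermediate
8 | (R,Z)-7-[(4-methoxybenzyl)oxy]-4,4,8-trimethylnona-1,5,8-trien-3-one | C=CC(=O)C(C)(C)/C=C\[C@@H](OCc1ccc(OC)cc1)C(C)=C | intermediate
9 | (R)-4-[(4-methoxybenzyl)oxy]-3,7,7-trimethylcyclohepta-2,5-dien-1-one | COc1ccc(CO[C@@H]2C=CC(C)(C)C(=O)C=C2C)cc1 | intermediate
10 | methyl vinyl ketone | CC(=O)C=C | starting material
11 | 2-(tert-butyldimethylsilyloxy)buta-1,3-diene | C=CC(=C)O[Si](C)(C)C(C)(C)C | intermediate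
12 | cis-fused bicyclic ketone: C5 ketone, C8=C9 tert-butyldimethylsilyl enol ether, C1 OPMB, C2=C3, H-6 and C11-methyl cis to the C1 oxygen | COc1ccc(CO[C@@H]2C=CC(C)(C)C(=O)[C@H]3CC=C(O[Si](C)(C)C(C)(C)C)C[C@@]23C)cc1 | intermediate
13 | C5 oxime of 12 (drawn with OH anti to C4; either oxime geometry serves) | COc1ccc(CO[C@@H]2C=CC(C)(C)/C(=N/O)[C@H]3CC=C(O[Si](C)(C)C(C)(C)C)C[C@@]23C)cc1 | intermediate
14 | C5 primary amine, nitrogen cis to C7 | COc1ccc(CO[C@@H]2C=CC(C)(C)[C@@H](N)[C@H]3CC=C(O[Si](C)(C)C(C)(C)C)C[C@@]23C)cc1 | intermediate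
15 | C5 trifluoroacetamide of 14 | COc1ccc(CO[C@@H]2C=CC(C)(C)[C@@H](NC(=O)C(F)(F)F)[C@H]3CC=C(O[Si](C)(C)C(C)(C)C)C[C@@]23C)cc1 | intermediate
16 | trifluoroacetamido enone: C9 ketone, C7=C8 | COc1ccc(CO[C@@H]2C=CC(C)(C)[C@@H](NC(=O)C(F)(F)F)[C@H]3C=CC(=O)C[C@@]23C)cc1 | intermediate
17 | N,O-bis(trimethylsilyl) cross-conjugated dienol ether of 16 (C7=C8, C9(OSiMe3)=C10) | COc1ccc(CO[C@@H]2C=CC(C)(C)[C@@H](N([Si](C)(C)C)C(=O)C(F)(F)F)[C@H]3C=CC(O[Si](C)(C)C)=C[C@@]23C)cc1 | intermediate
18 | α′-bromo enone: bromine at C10 cis to the C11 methyl | COc1ccc(CO[C@@H]2C=CC(C)(C)[C@@H](NC(=O)C(F)(F)F)[C@H]3C=CC(=O)[C@H](Br)[C@@]23C)cc1 | intermediate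
19 | N-trifluoroacetyl azatricycle: N bridging C5 and C10 | COc1ccc(CO[C@@H]2C=CC(C)(C)[C@@H]3[C@H]4C=CC(=O)[C@@H](N3C(=O)C(F)(F)F)[C@@]24C)cc1 | intermediate
20 | azatricyclic enone with NH bridging C5 and C10 (C9 ketone, C7=C8, C1 OPMB, C2=C3) | COc1ccc(CO[C@@H]2C=CC(C)(C)[C@@H]3[C@H]4C=CC(=O)[C@@H](N3)[C@@]24C)cc1 | intermediate
21 | N-benzyloxy-N-[4-(trifluoromethyl)benzoyl] hydrazide of 20 | COc1ccc(CO[C@@H]2C=CC(C)(C)[C@@H]3[C@H]4C=CC(=O)[C@@H](N3N(OCc5ccccc5)C(=O)c6ccc(cc6)C(F)(F)F)[C@@]24C)cc1 | intermediate
22 | isodiazene (1,1-diazene) of 20 | COc1ccc(CO[C@@H]2C=CC(C)(C)[C@@H]3[C@H]4C=CC(=O)[C@@H]([N+]3=[N-])[C@@]24C)cc1 | intermediate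
23 | tricyclic cyclobutane enone: C5–C10 bond, C9 ketone, C7=C8, C1 OPMB, C2=C3 | COc1ccc(CO[C@@H]2C=CC(C)(C)[C@@H]3[C@H]4C=CC(=O)[C@@H]3[C@@]24C)cc1 | intermediate
24 | C9 tertiary allylic alcohol: C9 methyl on the face of the C5 bridge, C7=C8 | COc1ccc(CO[C@@H]2C=CC(C)(C)[C@@H]3[C@H]4C=C[C@](C)(O)[C@@H]3[C@@]24C)cc1 | intermediate
25 | transposed enone: C7 ketone, C8=C9 with C9 methyl, C1 OPMB | COc1ccc(CO[C@@H]2C=CC(C)(C)[C@@H]3[C@H]4C(=O)C=C(C)[C@@H]3[C@@]24C)cc1 | intermediate
26 | C1 alcohol: C7 enone, C2=C3 | O[C@@H]1C=CC(C)(C)[C@@H]2[C@H]3C(=O)C=C(C)[C@@H]2[C@@]13C | intermediate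
27 | C1 angelate: C7 enone, C2=C3 | C/C=C(/C)C(=O)O[C@@H]1C=CC(C)(C)[C@@H]2[C@H]3C(=O)C=C(C)[C@@H]2[C@@]13C | intermediate
28 | C1 angelate C2,C3-diol: both hydroxyls trans to the C1 ester | C/C=C(/C)C(=O)O[C@@H]1[C@@H](O)[C@@H](O)C(C)(C)[C@@H]2[C@H]3C(=O)C=C(C)[C@@H]2[C@@]13C | intermediate
29 | CNP0251293.1 | C/C=C(/C)C(=O)O[C@@H]1[C@@H](OC(=O)CC(C)C)[C@@H](O)C(C)(C)[C@@H]2[C@H]3C(=O)C=C(C)[C@@H]2[C@@]13C | target

**Step count**
Total: 20 steps. Longest linear sequence: 19 steps (steps 1–6 and 8–20, from 1 to 29); step 7 is a one-step side branch.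

**Steps most likely to fail**

Step 14 (nitrogen deletion). The bulky anomeric amide may aminate the hindered bridging nitrogen too slowly, or the C5/C10 biradical may leak into scission of the C6–C11 bond or into hydrogen transfer instead of collapsing. The fallback sets out from 20 and returns at 23. It makes the isodiazene in two separate stages, the classical oxidation of a 1,1-disubstituted hydrazine. Compound 20 is N-aminated with the small electrophile hydroxylamine-O-sulfonic acid (KOH, H2O/THF, 0 °C) to the N-amino azatricycle F1. F1 is then oxidised with PhI(OAc)2 in CH2Cl2 at −40 °C to isodiazene 22, which loses N2 to give 23. N–N bond formation is then no longer limited by reagent size, and extrusion takes place cold, where cage recombination is most favoured.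

Step 8 (Diels–Alder). Attack at the fully substituted C11 may be too slow at the low temperature that the secondary allylic PMB ether tolerates, so that ionisation of the C1 ether by the silyl Lewis acid, or loss of facial selectivity, takes over. The fallback sets out from 9 and returns at 16. An acid-free thermal cycloaddition with the more electron-rich (E)-1-(dimethylamino)-3-(tert-butyldimethylsilyloxy)buta-1,3-diene in toluene at 80–110 °C should give, with the same regiochemistry and face selectivity, the C7-dimethylamino cycloadduct F2. This is carried through the same oximation to the oxime F3, LiAlH4 reduction to the amine F4 and trifluoroacetylation to the trifluoroacetamide F5. Aqueous HF in MeCN then removes the silyl group and eliminates dimethylamine to give enone 16 directly, without the palladium step.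

Step 10 (C5 amine). Hydride delivery to the hindered C5 oxime may be slow, or may occur on the concave face, which would put nitrogen on the face from which C10 cannot be reached. The fallback sets out from 13 and returns at 14. The oxime is first deoxygenated with Bu3P and PhSSPh to the N-unsubstituted ketimine F6, which, unlike the oxime, accepts the bulky hydride LiBH(s-Bu)3 (THF, −78 °C). Attack of this reagent is governed by steric approach from the open convex face and should give amine 14 with nitrogen on the concave face; 14 is then trifluoroacetylated as in step 10.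

Further compounds
F1 | step 14 | N-amino azatricycle (1,1-disubstituted hydrazine of 20) | COc1ccc(CO[C@@H]2C=CC(C)(C)[C@@H]3[C@H]4C=CC(=O)[C@@H](N3N)[C@@]24C)cc1
F2 | step 8 | C7-dimethylamino cycloadduct: C5 ketone, C8=C9 silyl enol ether, C7 configuration not defined | COc1ccc(CO[C@@H]2C=CC(C)(C)C(=O)[C@H]3C(N(C)C)C=C(O[Si](C)(C)C(C)(C)C)C[C@@]23C)cc1
F3 | step 8 | C5 oxime of F2 | COc1ccc(CO[C@@H]2C=CC(C)(C)/C(=N/O)[C@H]3C(N(C)C)C=C(O[Si](C)(C)C(C)(C)C)C[C@@]23C)cc1
F4 | step 8 | C5 primary amine from F3, nitrogen cis to C7 | COc1ccc(CO[C@@H]2C=CC(C)(C)[C@@H](N)[C@H]3C(N(C)C)C=C(O[Si](C)(C)C(C)(C)C)C[C@@]23C)cc1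
F5 | step 8 | C5 trifluoroacetamide of F4 | COc1ccc(CO[C@@H]2C=CC(C)(C)[C@@H](NC(=O)C(F)(F)F)[C@H]3C(N(C)C)C=C(O[Si](C)(C)C(C)(C)C)C[C@@]23C)cc1
F6 | step 10 | C5 N-unsubstituted ketimine of 12 | COc1ccc(CO[C@@H]2C=CC(C)(C)C(=N)[C@H]3CC=C(O[Si](C)(C)C(C)(C)C)C[C@@]23C)cc1
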